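**Plan**
Labels follow the target's decalin: ring A = C1–C4, C4a, C8a; ring B = C4a, C5–C8, C8a; C11 = the OCH2 carbon on C5.
Retrosynthetic cuts, in order: the C11–O aryl ether; the C1 and C6 methyl groups; C6=C7 of ring B (aldol condensation); C4a–C5 (ester enolate Claisen rearrangement); ring A (Diels–Alder reaction).
Forward: ring A is made first with C8a already quaternary, the C5 side chain is joined at C4a by a [3,3] shift, and ring B is closed last onto the finished ring A.
Enabling feature: in ring B the carbons C6, C7 and C8 are bracketed by the fully substituted C5 and C8a, so a C8 acetyl group on C8a has α-hydrogens only at C7 and a C6 formyl group on C5 has none; one enolate and one acceptor can give only one cyclohexenone.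
Stereochemistry: C8a from the Diels–Alder catalyst; C4a and C5 by chirality transfer from a CBS-derived carbinol through a chelation-fixed ketene acetal; C6 by axial cuprate addition anti to the axial C5 methyl; C1 by equilibration to the equatorial methyl.
End game: C8 deoxygenation, C2 allylic oxidation, C1 methylation, hydrogenation, deprotection and Mitsunobu etherification with isofraxidin.

Key step: step 13

Remark: systematic names of the ring B ketones of steps 13–15 number the carbonyl carbon as position 1; the discussion uses the target labels throughout, also for monocyclic intermediates.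
Assumption: in step 2 the (R)-configured oxazaborolidinium catalyst is taken to give the (R) aldehyde; if the diene added to the other face, the (S)-catalyst would be used with no other change.

**Step 1**
Reactants: 1 but-3-en-2-one (methyl vinyl ketone)
Product: 2 2-(triisopropylsilyloxy)buta-1,3-diene
Conditions: TIPSOTf, Et3N, Et2O, 0 °C to rt
Reagents that add atoms: triisopropylsilyl trifluoromethanesulfonate, CC(C)[Si](OS(=O)(=O)C(F)(F)F)(C(C)C)C(C)C
Why: Soft enolisation of an enone with a silyl triflate and a tertiary amine is the standard preparation of 2-silyloxy dienes, and the bulky triisopropylsilyl group is chosen so that the enol ether survives the acidic catalyst of step 2 without entering a Mukaiyama aldol reaction with the aldehyde.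

**Step 2**
Reactants: 2 2-(triisopropylsilyloxy)buta-1,3-diene; 3 2-methylprop-2-enal (methacrolein)
Product: 4 (1R)-1-methyl-4-(triisopropylsilyloxy)cyclohex-3-ene-1-carbaldehyde
Conditions: (R)-o-tolyl-CBS-oxazaborolidine (15 mol %), Tf2NH (12 mol %), CH2Cl2, −78 °C
Reagents that add atoms: none
Why: Enantioselective Diels–Alder reaction under chiral oxazaborolidinium catalysis, in which the 2-siloxy group directs the usual para regiochemistry and the catalyst-bound s-trans enal exposes one face to the diene, so that the quaternary carbon (later C8a) is created as the only stereocentre.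

**Step 3**
Reactants: 4 silyloxy cyclohexene carbaldehyde
Product: 5 {[(4R)-4-ethenyl-4-methylcyclohex-1-en-1-yl]oxy}tri(propan-2-yl)silane
Conditions: Ph3PCH3Br, KOt-Bu, THF, 0 °C to rt
Reagents that add atoms: methyltriphenylphosphonium bromide, C[P+](c1ccccc1)(c1ccccc1)c1ccccc1.[Br-]
Why: Wittig methylenation of a non-enolisable aldehyde cannot disturb the quaternary stereocentre and leaves the base-stable triisopropylsilyl enol ether intact, turning the formyl group into the vinyl group that stands in for the C8 acetyl unit.

**Step 4**
Reactants: 5 vinyl silyl enol ether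
Product: 6 (4S)-4-ethenyl-4-methylcyclohex-2-en-1-one
Conditions: Pd(OAc)2 (1.1 equiv), MeCN, 40 °C
Reagents that add atoms: none
Why: Saegusa–Ito oxidation, in which palladium diacetate converts the silyl enol ether into a palladium enolate whose only β-hydrogens lie on the methylene next to the quaternary carbon, so β-hydride elimination gives the 4,4-disubstituted cyclohex-2-enone with the stereocentre untouched (its descriptor becomes S only through the priority rules).

**Step 5**
Reactants: 6 (4S)-4-ethenyl-4-methylcyclohex-2-en-1-one
Product: 7 (1R,4S)-4-ethenyl-4-methylcyclohex-2-en-1-ol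
Conditions: (S)-Me-CBS-oxazaborolidine (20 mol %), catecholborane (1.5 equiv), toluene, −78 °C; aq NaOH work-up
Reagents that add atoms: none
Why: Corey–Bakshi–Shibata reduction, in which the alkenyl arm of the enone acts as the large group so that the (S)-catalyst should give the 1R carbinol under reagent control (the remote quaternary carbon carries two groups of similar size), placing the hydroxyl group cis to the methyl group as the later [3,3] shift requires, while catecholborane at low temperature does not hydroborate the alkenes.

**Step 6**
Reactants: 8 methyl (2S)-3-hydroxy-2-methylpropanoate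
Product: 9 methyl (2S)-3-(methoxymethoxy)-2-methylpropanoate
Conditions: MOMCl, i-Pr2NEt, CH2Cl2, 0 °C to rt
Reagents that add atoms: chloromethyl methyl ether, COCCl
Why: Standard alkylation of a primary alcohol with chloromethyl methyl ether gives the MOM ether, chosen because its oxygens chelate lithium in step 9 and because it withstands every basic, reducing and oxidising step up to step 19.

**Step 7**
Reactants: 9 MOM-protected methyl ester
Product: 10 (2S)-3-(methoxymethoxy)-2-methylpropanoic acid
Conditions: LiOH, THF/H2O, rt; then 1 M HCl to pH 3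
Reagents that add atoms: lithium hydroxide, [Li+].[OH-]
Why: Ester saponification is routine, the acetal tolerates the brief mild acidification, and any loss of configuration at the α-carbon is irrelevant because this centre is made planar in step 9 (the racemic ester would serve equally).

**Step 8**
Reactants: 7 (1R,4S)-4-ethenyl-4-methylcyclohex-2-en-1-ol; 10 (2S)-3-(methoxymethoxy)-2-methylpropanoic acid
Product: 11 (1R,4S)-4-ethenyl-4-methylcyclohex-2-en-1-yl (2S)-3-(methoxymethoxy)-2-methylpropanoate
Conditions: DCC, DMAP (cat.), CH2Cl2, 0 °C to rt
Reagents that add atoms: none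
Why: Steglich esterification acylates the secondary allylic alcohol at oxygen with retention of the carbinol configuration and without allylic transposition.

**Step 9**
Reactants: 11 allylic ester
Product: 15 (2R)-2-[(1R,6S)-6-ethenyl-6-methylcyclohex-2-en-1-yl]-3-(methoxymethoxy)-2-methylpropanoic acid, via lithium enolate 12 (not isolated), via silyl ketene acetal 13 (not isolated), via trimethylsilyl ester 14 (not isolated)
Conditions: LDA (1.3 equiv), THF, −78 °C; TMSCl/Et3N, −78 °C to rt, then 65 °C; 1 M HCl work-up
Reagents that add atoms: none
Why: Ireland–Claisen rearrangement, in which LDA deprotonates the ester with lithium held between the carbonyl oxygen and the β-MOM oxygens to give enolate 12 with the CH2OMOM group cis to OLi (the in-plane chelate also keeps the C–O bond orthogonal to the enolate π system and so suppresses β-elimination), silylation freezes this geometry in ketene acetal 13, and the suprafacial [3,3] shift through a chair-like transition state (a boat would force the C5 methyl group to eclipse the quaternary C8a) forms the C4a–C5 bond on the ring face that carried the ester oxygen, cis to the C8a methyl group, so that C4a is set by the carbinol and C5 by the ketene acetal geometry before silyl ester 14 is hydrolysed on work-up.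

**Step 10**
Reactants: 15 Claisen acid
Product: 16 (2S)-2-[(1R,6S)-6-ethenyl-6-methylcyclohex-2-en-1-yl]-3-(methoxymethoxy)-2-methylpropan-1-ol
Conditions: LiAlH4, THF, 0 °C to reflux; Fieser work-up
Reagents that add atoms: none
Why: Lithium aluminium hydride reduces even a neopentyl carboxylic acid to the primary alcohol while the acetal and both alkenes are inert, bringing C6 to the alcohol level (the C5 descriptor changes only through the priority rules).

**Step 11**
Reactants: 16 primary alcohol
Product: 17 (2R)-2-[(1R,6S)-6-ethenyl-6-methylcyclohex-2-en-1-yl]-3-(methoxymethoxy)-2-methylpropanal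
Conditions: Dess–Martin periodinane, CH2Cl2, rt
Reagents that add atoms: none
Why: Dess–Martin oxidation of a hindered primary alcohol stops at the aldehyde, which sits on the fully substituted C5 and therefore can neither epimerise nor eliminate the β-alkoxy group.

**Step 12**
Reactants: 17 vinyl aldehyde
Product: 18 (2R)-2-[(1S,6R)-6-acetyl-6-methylcyclohex-2-en-1-yl]-3-(methoxymethoxy)-2-methylpropanal
Conditions: PdCl2 (20 mol %), CuCl (1 equiv), O2 (1 atm), DMF/H2O (7:1), rt
Reagents that add atoms: water, O
Why: Wacker–Tsuji oxidation, in which divalent palladium binds the monosubstituted vinyl group in preference to the 1,2-disubstituted ring alkene and water attacks the internal carbon, so the C8 methyl ketone should form while the non-enolisable aldehyde and the acetal are spectators (the ring descriptors change only through the priority rules).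

**Step 13**
Reactants: 18 keto aldehyde
Product: 20 (4R,4aS,8aR)-4-[(methoxymethoxy)methyl]-4,8a-dimethyl-4a,7,8,8a-tetrahydronaphthalen-1(4H)-one, via ketol 19 (not isolated)
Conditions: KOH (2 equiv), MeOH, rt to 50 °C
Reagents that add atoms: none
Why: Methanolic KOH reversibly deprotonates the only enolisable position of 18, the C7 methyl group of the acetyl unit (C8a carries no hydrogen and the C6 formyl group sits on the fully substituted C5), and the C7 enolate adds to the C6 aldehyde to give ketol 19, which loses water by an E1cB pathway to the conjugated enone 20. The closest known reaction is the base-mediated aldol condensation of 1,5-keto aldehydes, the ring-closing half of a Robinson annulation. Ring B closes in a 6-(enolendo)-exo-trig mode, allowed by the Baldwin rules, and because the two side arms on ring A are trans and both pseudoequatorial the chain reaches without strain and a trans-fused bicycle results. No stereocentre is formed, and C4a, C5 and C8a carry no acidic hydrogen next to a carbonyl group and cannot epimerise. The step needs only chemoselectivity, ketone enolate onto aldehyde rather than intermolecular condensation or loss of the C11 carbon by retro-aldol cleavage; this is secured by the single enolate and single acceptor, by the intramolecular six-membered closure, by the MOM ether on the C11 oxygen, and by dehydration to the enone, which makes the closure irreversible.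

**Step 14**
Reactants: 20 ring B enone
Product: 22 (3R,4R,4aS,8aR)-4-[(methoxymethoxy)methyl]-3,4,8a-trimethyl-3,4,4a,7,8,8a-hexahydronaphthalen-1(2H)-one, via silyl enol ether 21 (not isolated)
Conditions: Me2CuLi (from CuI and MeLi), TMSCl, Et2O/THF, −78 to −20 °C; then 1 M HCl, THF, 0 °C
Reagents that add atoms: lithium dimethylcuprate, [Li+].C[Cu-]C (made in the flask from methyllithium, [Li]C, and CuI)
Why: Conjugate addition of the Gilman cuprate, accelerated by TMSCl, delivers methyl to C6 along the axial trajectory that leads directly to the chair enolate, which is the β face anti to the pseudoaxial C5 methyl group that blocks the α face, so the C6 methyl group should end up axial and trans to the C5 methyl group, and silyl enol ether 21 is hydrolysed on work-up.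

**Step 15**
Reactants: 22 ring B ketone
Product: 24 (4aR,5R,6R,8aS)-5-[(methoxymethoxy)methyl]-5,6,8a-trimethyl-1,2,4a,5,6,7,8,8a-octahydronaphthalene, via hydrazone 23 (not isolated)
Conditions: N2H4·H2O, KOH, diethylene glycol, 130 °C then 200 °C, under N2
Reagents that add atoms: none
Why: Wolff–Kishner reduction in the Huang-Minlon form, a classical way to remove a decalone carbonyl next to an angular methyl group, converts hydrazone 23 into the C8 methylene with loss of dinitrogen while the isolated alkene and the base-stable acetal persist, C6 and C8a cannot epimerise, and exclusion of air prevents diimide reduction of the alkene.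

**Step 16**
Reactants: 24 ring A alkene
Product: 25 (4aR,5R,6R,8aR)-5-[(methoxymethoxy)methyl]-5,6,8a-trimethyl-4a,5,6,7,8,8a-hexahydronaphthalen-2(1H)-one
Conditions: CrO3, 3,5-dimethylpyrazole, CH2Cl2, −20 °C
Reagents that add atoms: chromium trioxide, O=[Cr](=O)=O
Why: Allylic oxidation with the chromium trioxide–3,5-dimethylpyrazole complex attacks the only accessible allylic C–H bonds, those of the C2 methylene (H-4a is buried between the fully substituted C5 and C8a), and should place oxygen at C2 rather than at the shielded C4, giving the C2 enone with the alkene retained at C3=C4 while the acetal and the saturated ring B are left alone by hexavalent chromium at this temperature.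

**Step 17**
Reactants: 25 ring A enone
Product: 27 (1S,4aR,5R,6R,8aS)-5-[(methoxymethoxy)methyl]-1,5,6,8a-tetramethyl-4a,5,6,7,8,8a-hexahydronaphthalen-2(1H)-one, via lithium dienolate 26 (not isolated)
Conditions: LDA (1.1 equiv), THF, −78 °C; MeI, −78 to −30 °C
Reagents that add atoms: iodomethane, CI
Why: Kinetic deprotonation of the enone by LDA occurs at C1, the only α′ position, to give the cross-conjugated dienolate 26, which iodomethane alkylates at C1 from the face anti to the axial C8a methyl group, so the 1β (axial) methyl epimer is expected to predominate, and either epimer serves because C1 is equilibrated in step 18.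

**Step 18**
Reactants: 27 C1-methylated enone
Product: 29 (1R,4aR,5R,6R,8aS)-5-[(methoxymethoxy)methyl]-1,5,6,8a-tetramethyloctahydronaphthalen-2(1H)-one, via 1-epi ketone 28 (not isolated)
Conditions: H2 (1 atm), 10% Pd/C, EtOAc, rt; filter; then NaOMe, MeOH, rt
Reagents that add atoms: none
Why: Hydrogenation over palladium saturates the conjugated C3=C4 alkene without creating a stereocentre or touching the ketone and the acetal, and methoxide then equilibrates C1 through the enolate to the equatorial α-methyl epimer, cis to the C8a methyl group, which avoids the two syn-axial hydrogens of the axial epimer and is the arrangement found in the A ring of friedelin.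

**Step 19**
Reactants: 29 MOM-protected ketone
Product: 30 (1R,4aR,5R,6R,8aS)-5-(hydroxymethyl)-1,5,6,8a-tetramethyloctahydronaphthalen-2(1H)-one
Conditions: conc. HCl (cat.), MeOH, 45 °C
Reagents that add atoms: none
Why: Acid-catalysed acetal exchange with methanol releases the neopentyl alcohol and dimethoxymethane, the ketone is recovered unchanged after aqueous work-up, and C1 already stands in its equilibrium configuration.

**Step 20**
Reactants: 30 keto alcohol; 31 isofraxidin (7-hydroxy-6,8-dimethoxy-2H-chromen-2-one)
Product: 32 6,8-dimethoxy-7-{[(1R,2R,4aS,5R,8aR)-1,2,4a,5-tetramethyl-6-oxodecahydronaphthalen-1-yl]methoxy}-2H-chromen-2-one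
Conditions: PPh3, DIAD, THF (about 3 M), sonication, rt to 40 °C
Reagents that add atoms: none
Why: Mitsunobu etherification, in which the alkoxyphosphonium ion of the primary alcohol is displaced at C11 by the phenoxide of isofraxidin, an acidic phenol well suited as the nucleophile, and because C11 is neopentyl the reaction is run at high concentration with sonication, conditions known to couple neopentyl alcohols with ortho-disubstituted phenols; no stereocentre is involved.

**Compound list**
1 | but-3-en-2-one (methyl vinyl ketone) | CC(=O)C=C | starting material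
2 | 2-(triisopropylsilyloxy)buta-1,3-diene | C=CC(=C)O[Si](C(C)C)(C(C)C)C(C)C | intermediate
3 | 2-methylprop-2-enal (methacrolein) | CC(=C)C=O | starting material
4 | (1R)-1-methyl-4-(triisopropylsilyloxy)cyclohex-3-ene-1-carbaldehyde | O=C[C@@]1(C)CC=C(O[Si](C(C)C)(C(C)C)C(C)C)CC1 | intermediate
5 | {[(4R)-4-ethenyl-4-methylcyclohex-1-en-1-yl]oxy}tri(propan-2-yl)silane | C=C[C@@]1(C)CC=C(O[Si](C(C)C)(C(C)C)C(C)C)CC1 | intermediate
6 | (4S)-4-ethenyl-4-methylcyclohex-2-en-1-one | C=C[C@@]1(C)C=CC(=O)CC1 | intermediate
7 | (1R,4S)-4-ethenyl-4-methylcyclohex-2-en-1-ol (hydroxyl cis to methyl) | C=C[C@@]1(C)C=C[C@H](O)CC1 | intermediate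
8 | methyl (2S)-3-hydroxy-2-methylpropanoate | COC(=O)[C@@H](C)CO | starting material
9 | methyl (2S)-3-(methoxymethoxy)-2-methylpropanoate | COC(=O)[C@@H](C)COCOC | intermediate
10 | (2S)-3-(methoxymethoxy)-2-methylpropanoic acid | OC(=O)[C@@H](C)COCOC | intermediate
11 | (1R,4S)-4-ethenyl-4-methylcyclohex-2-en-1-yl (2S)-3-(methoxymethoxy)-2-methylpropanoate | C=C[C@@]1(C)C=C[C@H](OC(=O)[C@@H](C)COCOC)CC1 | intermediate
12 | lithium (E)-enolate of ester 11, CH2OMOM cis to OLi | [Li]O/C(O[C@H]1C=C[C@](C)(C=C)CC1)=C(\COCOC)C | intermediate
13 | (Z)-trimethylsilyl ketene acetal of ester 11, CH2OMOM cis to OSiMe3 | C[Si](C)(C)O/C(O[C@H]1C=C[C@](C)(C=C)CC1)=C(\COCOC)C | intermediate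
14 | trimethylsilyl (2R)-2-[(1R,6S)-6-ethenyl-6-methylcyclohex-2-en-1-yl]-3-(methoxymethoxy)-2-methylpropanoate | C[Si](C)(C)OC(=O)[C@@](C)(COCOC)[C@@H]1C=CCC[C@@]1(C)C=C | intermediate
15 | (2R)-2-[(1R,6S)-6-ethenyl-6-methylcyclohex-2-en-1-yl]-3-(methoxymethoxy)-2-methylpropanoic acid (side chain cis to the ring methyl) | OC(=O)[C@@](C)(COCOC)[C@@H]1C=CCC[C@@]1(C)C=C | intermediate
16 | (2S)-2-[(1R,6S)-6-ethenyl-6-methylcyclohex-2-en-1-yl]-3-(methoxymethoxy)-2-methylpropan-1-ol | OC[C@@](C)(COCOC)[C@@H]1C=CCC[C@@]1(C)C=C | intermediate
17 | (2R)-2-[(1R,6S)-6-ethenyl-6-methylcyclohex-2-en-1-yl]-3-(methoxymethoxy)-2-methylpropanal | O=C[C@@](C)(COCOC)[C@@H]1C=CCC[C@@]1(C)C=C | intermediate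
18 | (2R)-2-[(1S,6R)-6-acetyl-6-methylcyclohex-2-en-1-yl]-3-(methoxymethoxy)-2-methylpropanal (key-step precursor) | O=C[C@@](C)(COCOC)[C@@H]1C=CCC[C@@]1(C)C(C)=O | intermediate
19 | (4R,4aS,8aR)-3-hydroxy-4-[(methoxymethoxy)methyl]-4,8a-dimethyl-3,4,4a,7,8,8a-hexahydronaphthalen-1(2H)-one, both carbinol epimers | COCOC[C@@]1(C)[C@@H]2C=CCC[C@@]2(C)C(=O)CC1O | intermediate
20 | (4R,4aS,8aR)-4-[(methoxymethoxy)methyl]-4,8a-dimethyl-4a,7,8,8a-tetrahydronaphthalen-1(4H)-one (trans-fused; target labels: C8 ketone, C6=C7 and C3=C4 alkenes) | COCOC[C@@]1(C)[C@@H]2C=CCC[C@@]2(C)C(=O)C=C1 | intermediate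
21 | trimethylsilyl enol ether of ketone 22 (OSiMe3 on the former carbonyl carbon, double bond to the ring B methine next to it; stereocentres as in 22) | COCOC[C@@]1(C)[C@@H]2C=CCC[C@@]2(C)C(O[Si](C)(C)C)=C[C@H]1C | intermediate
22 | (3R,4R,4aS,8aR)-4-[(methoxymethoxy)methyl]-3,4,8a-trimethyl-3,4,4a,7,8,8a-hexahydronaphthalen-1(2H)-one (C6 methyl axial, trans to the C5 methyl) | COCOC[C@@]1(C)[C@@H]2C=CCC[C@@]2(C)C(=O)C[C@H]1C | intermediate
23 | hydrazone of ketone 22 (C=N–NH2 in place of the carbonyl group; stereocentres as in 22) | COCOC[C@@]1(C)[C@@H]2C=CCC[C@@]2(C)C(=NN)C[C@H]1C | intermediate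
24 | (4aR,5R,6R,8aS)-5-[(methoxymethoxy)methyl]-5,6,8a-trimethyl-1,2,4a,5,6,7,8,8a-octahydronaphthalene | COCOC[C@@]1(C)[C@@H]2C=CCC[C@@]2(C)CC[C@H]1C | intermediate
25 | (4aR,5R,6R,8aR)-5-[(methoxymethoxy)methyl]-5,6,8a-trimethyl-4a,5,6,7,8,8a-hexahydronaphthalen-2(1H)-one | COCOC[C@@]1(C)[C@@H]2C=CC(=O)C[C@@]2(C)CC[C@H]1C | intermediate
26 | lithium dienolate of enone 25 (OLi on C2, C1=C2 and C3=C4 double bonds; stereocentres as in 25) | COCOC[C@@]1(C)[C@@H]2C=CC(O[Li])=C[C@@]2(C)CC[C@H]1C | intermediate
27 | (1S,4aR,5R,6R,8aS)-5-[(methoxymethoxy)methyl]-1,5,6,8a-tetramethyl-4a,5,6,7,8,8a-hexahydronaphthalen-2(1H)-one (C1 methyl trans to the C8a methyl) | COCOC[C@@]1(C)[C@@H]2C=CC(=O)[C@@H](C)[C@@]2(C)CC[C@H]1C | intermediate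
28 | (1S,4aR,5R,6R,8aS)-5-[(methoxymethoxy)methyl]-1,5,6,8a-tetramethyloctahydronaphthalen-2(1H)-one (C1 methyl axial) | COCOC[C@@]1(C)[C@@H]2CCC(=O)[C@@H](C)[C@@]2(C)CC[C@H]1C | intermediate
29 | (1R,4aR,5R,6R,8aS)-5-[(methoxymethoxy)methyl]-1,5,6,8a-tetramethyloctahydronaphthalen-2(1H)-one (C1 methyl equatorial) | COCOC[C@@]1(C)[C@@H]2CCC(=O)[C@H](C)[C@@]2(C)CC[C@H]1C | intermediate
30 | (1R,4aR,5R,6R,8aS)-5-(hydroxymethyl)-1,5,6,8a-tetramethyloctahydronaphthalen-2(1H)-one | OC[C@@]1(C)[C@@H]2CCC(=O)[C@H](C)[C@@]2(C)CC[C@H]1C | intermediate
31 | isofraxidin (7-hydroxy-6,8-dimethoxy-2H-chromen-2-one) | COc1cc2ccc(=O)oc2c(OC)c1O | starting material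
32 | 6,8-dimethoxy-7-{[(1R,2R,4aS,5R,8aR)-1,2,4a,5-tetramethyl-6-oxodecahydronaphthalen-1-yl]methoxy}-2H-chromen-2-one (CNP0225022.1) | COc1cc2ccc(=O)oc2c(OC)c1OC[C@@]1(C)[C@@H]2CCC(=O)[C@H](C)[C@@]2(C)CC[C@H]1C | target

**Step count**
Total: 20 steps. Longest linear sequence: 18 steps (steps 1–5 and 8–20, from methyl vinyl ketone); steps 6 and 7 prepare the acid component.

**Steps most likely to fail**

Step 9 (Ireland–Claisen rearrangement). Two processes may go wrong. First, control over which face of the ketene acetal carbon bonds to C4a may be poor: a boat-like transition state, or enolisation without the lithium chelate, would invert C5 relative to C4a. Second, bond formation at the crowded C4a may be slow enough for the ketene acetal to decay. The fallback uses the fact that the two oxygenated carbons on C5 differ only in oxidation level and protection, so the wrong C5 epimer is corrected by exchanging their roles. It sets out from 11, where the same rearrangement now delivers the C5-epimeric acid F1. Aqueous HCl in THF removes the MOM group to give hydroxy acid F2. TBSCl and imidazole in DMF silylate both oxygens to give the silyl ester silyl ether F3. LiAlH4 reduces the silyl ester to the mono-silylated diol F4, whose free hydroxymethyl group is the former carboxyl carbon. MOMCl with i-Pr2NEt gives the MOM TBS diether F5, and TBAF in THF then frees the other hydroxymethyl group, which brings the route back at 16. A mixture of C5 epimers, once separated, would thus be funnelled to 16 from both sides.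

Step 20 (Mitsunobu etherification). SN2 displacement at the neopentyl C11 inside the alkoxyphosphonium ion may be too slow, so that the activated alcohol is consumed by side reactions of the betaine instead of by the hindered phenoxide. The fallback replaces the redox condensation by alkylation with a preformed, far better leaving group. It sets out from 30: Tf2O and 2,6-lutidine in CH2Cl2 at −78 °C should give the neopentyl triflate F6, which is then treated with 31 and Cs2CO3 in DMF at 25–50 °C and comes back to the route at 32.

Step 12 (Wacker–Tsuji oxidation). Oxypalladation of a vinyl group on the quaternary C8a may be slow or may turn to the terminal carbon, and prolonged exposure to oxygen and copper may over-oxidise the formyl group. The fallback installs the C8 oxygen by radical Markovnikov hydration instead of palladium catalysis. It sets out from 16 and bypasses step 11: Mukaiyama hydration (Co(acac)2 cat., PhSiH3, O2, i-PrOH, rt) should hydrate the monosubstituted alkene through a secondary C8 radical, giving diol F7 as a mixture of carbinol epimers. Swern oxidation of both hydroxyl groups at once (oxalyl chloride, DMSO, Et3N, CH2Cl2, −78 °C) then comes back to the route at 18.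

**Further compounds**
F1 | step 9 | (2S)-2-[(1R,6S)-6-ethenyl-6-methylcyclohex-2-en-1-yl]-3-(methoxymethoxy)-2-methylpropanoic acid (C5 epimer of 15) | OC(=O)[C@](C)(COCOC)[C@@H]1C=CCC[C@@]1(C)C=C
F2 | step 9 | (2S)-2-[(1R,6S)-6-ethenyl-6-methylcyclohex-2-en-1-yl]-3-hydroxy-2-methylpropanoic acid | OC(=O)[C@](C)(CO)[C@@H]1C=CCC[C@@]1(C)C=C
F3 | step 9 | tert-butyldimethylsilyl (2S)-3-[(tert-butyldimethylsilyl)oxy]-2-[(1R,6S)-6-ethenyl-6-methylcyclohex-2-en-1-yl]-2-methylpropanoate | CC(C)(C)[Si](C)(C)OC(=O)[C@](C)(CO[Si](C)(C)C(C)(C)C)[C@@H]1C=CCC[C@@]1(C)C=C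
F4 | step 9 | (2R)-3-[(tert-butyldimethylsilyl)oxy]-2-[(1R,6S)-6-ethenyl-6-methylcyclohex-2-en-1-yl]-2-methylpropan-1-ol | OC[C@](C)(CO[Si](C)(C)C(C)(C)C)[C@@H]1C=CCC[C@@]1(C)C=C
F5 | step 9 | tert-butyl{(2R)-2-[(1R,6S)-6-ethenyl-6-methylcyclohex-2-en-1-yl]-3-(methoxymethoxy)-2-methylpropoxy}dimethylsilane | COCOC[C@](C)(CO[Si](C)(C)C(C)(C)C)[C@@H]1C=CCC[C@@]1(C)C=C
F6 | step 20 | [(1R,2R,4aS,5R,8aR)-1,2,4a,5-tetramethyl-6-oxodecahydronaphthalen-1-yl]methyl trifluoromethanesulfonate | O=S(=O)(OC[C@@]1(C)[C@@H]2CCC(=O)[C@H](C)[C@@]2(C)CC[C@H]1C)C(F)(F)F
F7 | step 12 | (2S)-2-[(1S,6R)-6-(1-hydroxyethyl)-6-methylcyclohex-2-en-1-yl]-3-(methoxymethoxy)-2-methylpropan-1-ol, both carbinol epimers | OC[C@@](C)(COCOC)[C@@H]1C=CCC[C@@]1(C)C(C)O
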